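The route rests on cutting the C1–C5 bond of the cyclopentenone (C1 acetyl carbinol, C2=C3 dimethylalkene, C4 ketone, C5 spiro carbon, C6/C7 methylenes, C8 ether carbon, O9 ring oxygen). The feature used is that C5, shared by the oxolane and cyclopentenone rings, carries O9 and lies between C4=O and C1, a 1-oxaspiro[4.4]nonan-6-one array. Protonation of a dihydrofuranyl cyclobutenol turns C5 into an oxocarbenium ion. C1 then shifts from C4 to C5, which in one operation enlarges the strained ring to the enone, forms C1–C5 and creates the spiro centre. The precursor unites a resolved, squarate-derived cyclobutenone, whose C1 bears a silyl ether and a silylalkyne as masked acetyl, with a phytol-derived lithiodihydrofuran.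

Key step: step 12

Remark (stereochemical reading): the SMILES is (2S,5R,9S)-9-acetyl-9-hydroxy-2,7,8-trimethyl-2-[(4R,8R)-4,8,12-trimethyltridecyl]-1-oxaspiro[4.4]non-7-en-6-one. The C1 hydroxyl and O9 lie on opposite faces of the cyclopentenone, and C8 is S, so phytol must be epoxidised with L-(+)-tartrate.
Remark (dione): both methyl groups go onto the two adjacent squarate carbonyl carbons before any hydrolysis. An organolithium attacks 3-isopropoxy-4-methylcyclobutenedione at the carbonyl next to the alkoxy carbon, which would leave the two methyl groups 1,3 across the ring.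
Remark (C4 is a relay): C4 ends as a ketone, but its configuration decides from which face C5 reaches C1. The facial course of step 11 is therefore part of the stereocontrol of step 12.
Assumption: which chromatographic fraction of step 4 is the (4R)-alcohol is settled once, by anomalous-dispersion X-ray analysis of its 4-bromobenzoate, before material is carried on.

Step 1
Reactants: 1 diisopropyl squarate (3,4-diisopropoxycyclobut-3-ene-1,2-dione)
Product: 3 rac-2,3-diisopropoxy-4-methyl-4-(trimethylsilyloxy)cyclobut-2-en-1-one, via mono-adduct alkoxide 2 (not isolated)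
Conditions: MeLi (1.05 equiv), THF, −78 °C; then TMSCl, −78 → 0 °C
Reagents that add atoms: methyllithium [Li]C; chlorotrimethylsilane C[Si](C)(C)Cl
Why: Organolithium 1,2-addition to one of the two equivalent vinylogous-ester carbonyls of a squarate ester is fast at −78 °C and stops after one addition, and silylating the alkoxide in the flask avoids a dianion in the next addition.

Step 2
Reactants: 3 rac-2,3-diisopropoxy-4-methyl-4-(trimethylsilyloxy)cyclobut-2-en-1-one
Product: 5 3,4-dimethylcyclobut-3-ene-1,2-dione, via bis-adduct alkoxide 4 (not isolated)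
Conditions: MeLi (1.1 equiv), THF, −78 °C; then 3 M aq HCl, −78 °C → rt
Reagents that add atoms: methyllithium [Li]C; water O
Why: A second carbonyl 1,2-addition places the other methyl group on the adjacent ring carbon, and aqueous acid then effects the usual double allylic transposition of squarate adducts (each carbinol carbon becomes an alkene carbon, each isopropoxy carbon a carbonyl), which can only end in the 3,4-dimethyl dione.

Step 3
Reactants: 5 3,4-dimethylcyclobut-3-ene-1,2-dione; 6 trimethylsilylacetylene
Product: 8 rac-4-hydroxy-2,3-dimethyl-4-[(trimethylsilyl)ethynyl]cyclobut-2-en-1-one, via lithium acetylide 7 (not isolated)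
Conditions: 6, n-BuLi, THF, −78 °C; added to 5 (1.0 equiv), THF, −78 °C; sat. aq NH4Cl
Reagents that add atoms: none
Why: Lithium acetylide 1,2-addition to a cyclobutenedione is a standard entry to 4-alkynyl-4-hydroxycyclobutenones, the two carbonyls of 5 are equivalent and the alkoxide formed shields the second one, so one racemic mono-adduct should result.

Step 4
Reactants: 8 rac-4-hydroxy-2,3-dimethyl-4-[(trimethylsilyl)ethynyl]cyclobut-2-en-1-one
Product: 9 (4R)-4-hydroxy-2,3-dimethyl-4-[(trimethylsilyl)ethynyl]cyclobut-2-en-1-one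
Conditions: preparative SFC, amylose tris(3,5-dimethylphenylcarbamate) phase, CO2/i-PrOH, 30 °C
Reagents that add atoms: none
Why: No bond changes, since the enantiomers of a small rigid hydroxy ketone with a hydrogen-bond donor at the stereocentre are good candidates for separation on a carbamate-type polysaccharide phase, and this physical resolution fixes C1 of the target.

Step 5
Reactants: 9 (4R)-4-hydroxy-2,3-dimethyl-4-[(trimethylsilyl)ethynyl]cyclobut-2-en-1-one
Product: 10 (4R)-2,3-dimethyl-4-(triethylsilyloxy)-4-[(trimethylsilyl)ethynyl]cyclobut-2-en-1-one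
Conditions: TESOTf, 2,6-lutidine, CH2Cl2, −78 → 0 °C
Reagents that add atoms: triethylsilyl trifluoromethanesulfonate CC[Si](CC)(CC)OS(=O)(=O)C(F)(F)F
Why: Silyl triflate with a hindered pyridine base is the standard silylation of tertiary alcohols, the stereocentre is untouched, and TES is large enough to steer step 11 and survive catalytic acid yet still removable from a crowded tertiary position.

Step 6
Reactants: 11 natural (E,7R,11R)-phytol
Product: 12 [(2S,3S)-3-methyl-3-[(4R,8R)-4,8,12-trimethyltridecyl]oxiran-2-yl]methanol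
Conditions: Ti(OiPr)4 (10 mol %), L-(+)-DIPT (12 mol %), t-BuOOH, 4 Å MS, CH2Cl2, −20 °C
Reagents that add atoms: tert-butyl hydroperoxide CC(C)(C)OO
Why: This is a Katsuki–Sharpless asymmetric epoxidation of an E-trisubstituted allylic alcohol under reagent control, in which L-(+)-tartrate delivers oxygen as for geraniol to give the (2S,3S)-epoxide and so sets the future C8, while the remote 7R and 11R centres are bystanders.

Step 7
Reactants: 12 [(2S,3S)-3-methyl-3-[(4R,8R)-4,8,12-trimethyltridecyl]oxiran-2-yl]methanol
Product: 13 (2R,3S)-2-(iodomethyl)-3-methyl-3-[(4R,8R)-4,8,12-trimethyltridecyl]oxirane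
Conditions: I2, PPh3, imidazole, Et2O/MeCN, 0 °C
Reagents that add atoms: iodine [I][I]
Why: Appel-type iodination (Garegg–Samuelsson conditions) converts the primary alcohol by SN2 under near-neutral conditions that leave the trisubstituted epoxide and both its stereocentres spatially unchanged (the C2 descriptor changes only through priorities).

Step 8
Reactants: 13 (2R,3S)-2-(iodomethyl)-3-methyl-3-[(4R,8R)-4,8,12-trimethyltridecyl]oxirane
Product: 14 (3S,7R,11R)-3,7,11,15-tetramethylhexadec-1-en-3-ol
Conditions: activated Zn dust, AcOH (1.5 equiv), MeOH, 0 °C → rt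
Reagents that add atoms: none
Why: Zinc insertion into the C–I bond triggers β-elimination with opening of the epoxide (reductive 1,2-elimination of a 2,3-epoxy iodide), and since only the C2–O bond breaks the tertiary C–O stereocentre is retained.

Step 9
Reactants: 14 (3S,7R,11R)-3,7,11,15-tetramethylhexadec-1-en-3-ol
Product: 16 (5S)-5-methyl-5-[(4R,8R)-4,8,12-trimethyltridecyl]oxolan-2-ol (anomer mixture), via hydroxy aldehyde 15 (not isolated)
Conditions: Rh(acac)(CO)2 (0.5 mol %), Xantphos (1.5 mol %), CO/H2 (1:1, 20 bar), toluene, 80 °C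
Reagents that add atoms: carbon monoxide [C-]#[O+]
Why: Rhodium-catalysed hydroformylation with a wide-bite-angle diphosphine puts the formyl group on the terminal carbon of a vinyl group attached to a fully substituted carbon, a tertiary carbinol cannot isomerise to a carbonyl compound, and the γ-hydroxy aldehyde closes spontaneously to the lactol.

Step 10
Reactants: 16 (5S)-5-methyl-5-[(4R,8R)-4,8,12-trimethyltridecyl]oxolan-2-ol
Product: 18 (2S)-2-methyl-2-[(4R,8R)-4,8,12-trimethyltridecyl]-2,3-dihydrofuran, via anomeric mesylate 17 (not isolated)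
Conditions: MsCl, Et3N (excess), CH2Cl2, −40 °C → reflux; filtration through basic alumina
Reagents that add atoms: none
Why: Sulfonylation of the anomeric hydroxyl and base-induced 1,2-elimination is the usual dehydration of lactols to cyclic enol ethers, only C6 carries β-hydrogens so a single alkene can form, and C8 is not involved.

Step 11
Reactants: 18 (2S)-2-methyl-2-[(4R,8R)-4,8,12-trimethyltridecyl]-2,3-dihydrofuran; 10 (4R)-2,3-dimethyl-4-(triethylsilyloxy)-4-[(trimethylsilyl)ethynyl]cyclobut-2-en-1-one
Product: 20 (1S,4R)-2,3-dimethyl-1-{(5S)-5-methyl-5-[(4R,8R)-4,8,12-trimethyltridecyl]-4,5-dihydrofuran-2-yl}-4-(triethylsilyloxy)-4-[(trimethylsilyl)ethynyl]cyclobut-2-en-1-ol (OH cis to OTES), via lithiodihydrofuran 19 (not isolated)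
Conditions: 18, t-BuLi (0.95 equiv), THF/pentane, −78 → 0 °C; recool to −78 °C, add 10; H2O/THF quench at −78 °C; Et3N-deactivated silica
Reagents that add atoms: none
Why: α-Lithiation of a cyclic enol ether with t-BuLi followed by carbonyl 1,2-addition is standard for 2,3-dihydrofurans, a strained cyclobutenone without α-hydrogens accepts such nucleophiles readily, and approach on the face of the rod-like alkyne, anti to the bulky OTES group, should set C4 with OH cis to OTES.

Step 12
Reactants: 20 (1S,4R)-2,3-dimethyl-1-{(5S)-5-methyl-5-[(4R,8R)-4,8,12-trimethyltridecyl]-4,5-dihydrofuran-2-yl}-4-(triethylsilyloxy)-4-[(trimethylsilyl)ethynyl]cyclobut-2-en-1-ol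
Product: 22 (2S,5R,9R)-2,7,8-trimethyl-9-(triethylsilyloxy)-2-[(4R,8R)-4,8,12-trimethyltridecyl]-9-[(trimethylsilyl)ethynyl]-1-oxaspiro[4.4]non-7-en-6-one, via oxocarbenium ion 21 (not isolated)
Conditions: camphorsulfonic acid (10 mol %), anhydrous CH2Cl2/toluene, −40 → 0 °C; Et3N quench
Reagents that add atoms: none
Why: Proposed new method: the acid protonates the enol ether of 20 at C6 to give the C5 oxocarbenium ion 21, the C4–C1 σ bond (the long sp3–sp3 bond of the cyclobutene, aligned with the empty C5 orbital) shifts to C5, and the C4 hydroxyl collapses to the ketone and returns the proton, so the step is a catalytic isomerisation. The closest known reaction type is the oxonium-ion-triggered semipinacol enlargement of saturated 1-(4,5-dihydrofuran-2-yl)cyclobutanols to 1-oxaspiro[4.4]nonan-6-ones, whereas a cyclobutenol offering an sp2 migrant and a heteroatom-loaded sp3 migrant has not been put through it. The cyclopentenone ring is closed by ring enlargement through a suprafacial 1,2-carbon shift (four to five members, C1–C5 formed as C1–C4 breaks), not by an endo or exo cyclisation, and the oxolane ring is already in place. C1 migrates with retention and so carries the configuration secured in step 4, while the new centre C5 is set by the rotamer about C4–C5: with the dihydrofuranyl group on the alkyne face, the dipole-minimised (Cornforth-type) rotamer that holds C5=O9 anti to the C4–OH and C1–OSi dipoles places O9 trans to the silyloxy group, as the target requires. The step needs C1 to outrun vinylic C3, which should be secured by the weaker, more p-rich C4–C1 bond, by lone-pair support from the silyloxy oxygen, by the conjugated enone that only this shift produces, and by the housane-like strain that π-participation of C3 would cost. A weakly ionising medium, low temperature and a catalytic sulfonic acid should keep the shift concerted, avoiding opening to a pentadienyl cation that would erase C1, and should leave the tertiary TES ether and the C-silyl alkyne untouched.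

Step 13
Reactants: 22 (2S,5R,9R)-2,7,8-trimethyl-9-(triethylsilyloxy)-2-[(4R,8R)-4,8,12-trimethyltridecyl]-9-[(trimethylsilyl)ethynyl]-1-oxaspiro[4.4]non-7-en-6-one
Product: 23 (2S,5R,9S)-9-ethynyl-9-hydroxy-2,7,8-trimethyl-2-[(4R,8R)-4,8,12-trimethyltridecyl]-1-oxaspiro[4.4]non-7-en-6-one
Conditions: TBAF (3 equiv), AcOH (3 equiv), THF, 0 °C → rt
Reagents that add atoms: none
Why: Fluoride cleaves both the O–Si and the sp-C–Si bond, and buffering with acetic acid should keep the liberated β-hydroxy ketone from retro-aldol scrambling of C1 and C5 (the C9 descriptor changes only through priorities).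

Step 14
Reactants: 23 (2S,5R,9S)-9-ethynyl-9-hydroxy-2,7,8-trimethyl-2-[(4R,8R)-4,8,12-trimethyltridecyl]-1-oxaspiro[4.4]non-7-en-6-one
Product: 24 alpha-tocospiro A, (2S,5R,9S)-9-acetyl-9-hydroxy-2,7,8-trimethyl-2-[(4R,8R)-4,8,12-trimethyltridecyl]-1-oxaspiro[4.4]non-7-en-6-one
Conditions: Ph3PAuNTf2 (5 mol %), H2O (10 equiv), 1,4-dioxane, rt → 40 °C
Reagents that add atoms: water O
Why: Cationic monovalent gold activates the terminal alkyne for Markovnikov hydration at the internal carbon to give the methyl ketone, the competing Meyer–Schuster path would need attack at the terminal carbon and C1–O ionisation next to an electron-poor enone, and the acid-free medium touches no stereocentre.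

Compound list
1 | diisopropyl squarate | CC(C)OC1=C(OC(C)C)C(=O)C1=O | starting material
2 | lithium 2,3-diisopropoxy-1-methyl-4-oxocyclobut-2-en-1-olate (racemic) | CC(C)OC1=C(OC(C)C)C(C)(O[Li])C1=O | intermediate
3 | rac-2,3-diisopropoxy-4-methyl-4-(trimethylsilyloxy)cyclobut-2-en-1-one | CC(C)OC1=C(OC(C)C)C(C)(O[Si](C)(C)C)C1=O | intermediate
4 | lithium 2,3-diisopropoxy-1,4-dimethyl-4-(trimethylsilyloxy)cyclobut-2-en-1-olate (racemic cis/trans mixture, both converge) | CC(C)OC1=C(OC(C)C)C(C)(O[Si](C)(C)C)C1(C)O[Li] | intermediate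
5 | 3,4-dimethylcyclobut-3-ene-1,2-dione | CC1=C(C)C(=O)C1=O | intermediate
6 | trimethylsilylacetylene | C#C[Si](C)(C)C | starting material
7 | lithium (trimethylsilyl)acetylide | [Li]C#C[Si](C)(C)C | intermediate
8 | rac-4-hydroxy-2,3-dimethyl-4-[(trimethylsilyl)ethynyl]cyclobut-2-en-1-one | C[Si](C)(C)C#CC1(O)C(C)=C(C)C1=O | intermediate
9 | (4R)-4-hydroxy-2,3-dimethyl-4-[(trimethylsilyl)ethynyl]cyclobut-2-en-1-one | C[Si](C)(C)C#C[C@]1(O)C(C)=C(C)C1=O | intermediate
10 | (4R)-2,3-dimethyl-4-(triethylsilyloxy)-4-[(trimethylsilyl)ethynyl]cyclobut-2-en-1-one | C[Si](C)(C)C#C[C@]1(O[Si](CC)(CC)CC)C(C)=C(C)C1=O | intermediate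
11 | (E,7R,11R)-phytol | CC(C)CCC[C@@H](C)CCC[C@@H](C)CCC/C(C)=C/CO | starting material
12 | [(2S,3S)-3-methyl-3-[(4R,8R)-4,8,12-trimethyltridecyl]oxiran-2-yl]methanol | OC[C@@H]1O[C@@]1(C)CCC[C@H](C)CCC[C@H](C)CCCC(C)C | intermediate
13 | (2R,3S)-2-(iodomethyl)-3-methyl-3-[(4R,8R)-4,8,12-trimethyltridecyl]oxirane | C(I)[C@@H]1O[C@@]1(C)CCC[C@H](C)CCC[C@H](C)CCCC(C)C | intermediate
14 | (3S,7R,11R)-3,7,11,15-tetramethylhexadec-1-en-3-ol | C=C[C@](C)(CCC[C@H](C)CCC[C@H](C)CCCC(C)C)O | intermediate
15 | (4S,8R,12R)-4-hydroxy-4,8,12,16-tetramethylheptadecanal | O=CCC[C@](C)(CCC[C@H](C)CCC[C@H](C)CCCC(C)C)O | intermediate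
16 | (5S)-5-methyl-5-[(4R,8R)-4,8,12-trimethyltridecyl]oxolan-2-ol (anomer mixture) | OC1CC[C@](C)(CCC[C@H](C)CCC[C@H](C)CCCC(C)C)O1 | intermediate
17 | (5S)-5-methyl-5-[(4R,8R)-4,8,12-trimethyltridecyl]oxolan-2-yl methanesulfonate (anomer mixture) | CS(=O)(=O)OC1CC[C@](C)(CCC[C@H](C)CCC[C@H](C)CCCC(C)C)O1 | intermediate
18 | (2S)-2-methyl-2-[(4R,8R)-4,8,12-trimethyltridecyl]-2,3-dihydrofuran | C1=CC[C@](C)(CCC[C@H](C)CCC[C@H](C)CCCC(C)C)O1 | intermediate
19 | {(5S)-5-methyl-5-[(4R,8R)-4,8,12-trimethyltridecyl]-4,5-dihydrofuran-2-yl}lithium | [Li]C1=CC[C@](C)(CCC[C@H](C)CCC[C@H](C)CCCC(C)C)O1 | intermediate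
20 | (1S,4R)-2,3-dimethyl-1-{(5S)-5-methyl-5-[(4R,8R)-4,8,12-trimethyltridecyl]-4,5-dihydrofuran-2-yl}-4-(triethylsilyloxy)-4-[(trimethylsilyl)ethynyl]cyclobut-2-en-1-ol (OH cis to OTES) | C[Si](C)(C)C#C[C@]1(O[Si](CC)(CC)CC)C(C)=C(C)[C@]1(O)C2=CC[C@](C)(CCC[C@H](C)CCC[C@H](C)CCCC(C)C)O2 | intermediate
21 | C5 oxocarbenium ion formed from 20 by protonation at C6 (all stereocentres as in 20, camphorsulfonate counter-ion) | C[Si](C)(C)C#C[C@]1(O[Si](CC)(CC)CC)C(C)=C(C)[C@]1(O)C2=[O+][C@@](C)(CCC[C@H](C)CCC[C@H](C)CCCC(C)C)CC2 | intermediate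
22 | (2S,5R,9R)-2,7,8-trimethyl-9-(triethylsilyloxy)-2-[(4R,8R)-4,8,12-trimethyltridecyl]-9-[(trimethylsilyl)ethynyl]-1-oxaspiro[4.4]non-7-en-6-one | C[Si](C)(C)C#C[C@]1(O[Si](CC)(CC)CC)C(C)=C(C)C(=O)[C@@]12CC[C@](C)(CCC[C@H](C)CCC[C@H](C)CCCC(C)C)O2 | intermediate
23 | (2S,5R,9S)-9-ethynyl-9-hydroxy-2,7,8-trimethyl-2-[(4R,8R)-4,8,12-trimethyltridecyl]-1-oxaspiro[4.4]non-7-en-6-one | C#C[C@]1(O)C(C)=C(C)C(=O)[C@@]12CC[C@](C)(CCC[C@H](C)CCC[C@H](C)CCCC(C)C)O2 | intermediate
24 | alpha-tocospiro A | CC(=O)[C@]1(O)C(C)=C(C)C(=O)[C@@]12CC[C@](C)(CCC[C@H](C)CCC[C@H](C)CCCC(C)C)O2 | target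

Total step count: 14 (five to cyclobutenone 10, five to dihydrofuran 18, four after convergence).
Longest linear sequence: 9 steps (11 to 24 through steps 6–14). The branch from 1 is equally long (steps 1–5 and 11–14).

Steps most likely to fail

1. Step 12 (bears the label).
- **Processes at risk:**
  - migration of vinylic C3 in place of C1;
  - stepwise opening of the four-membered ring to a pentadienyl cation, which would erase the C1 configuration;
  - a shift through the rotamer that brings O9 onto the silyloxy face.
- **Fallback (known chemistry):** C1 is postponed until after the ring enlargement. The enlargement relies on an acyl shift, the established migration when 4-hydroxycyclobutenones expand to cyclopent-4-ene-1,3-diones. The fallback sets out from dione 5 and lithiodihydrofuran 19 (made from 18 as in step 11). 1,2-Addition at −78 °C gives 4-hydroxy-2,3-dimethyl-4-(dihydrofuranyl)cyclobutenone F1. Catalytic camphorsulfonic acid in CH2Cl2 protonates the enol ether and the acyl carbon moves to C5, giving the spiro enedione F2, in which C5 is not yet stereogenic. Ethynylmagnesium bromide (THF, −78 °C) then adds once to one carbonyl, preferably on the flank of the small ring oxygen, and creates C1 and C5 together. No preference between the two carbonyl groups is expected, so the diastereomers are separated by chromatography. The route is rejoined at 23, and steps 3–5 are no longer needed.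

2. Step 11.
- **Processes at risk:**
  - incomplete metalation, with left-over t-BuLi attacking the ketone;
  - proton transfer from the ring methyl groups of 10 to the basic vinyllithium;
  - drift of the TES group or anionic ring opening in the lithium alkoxide;
  - weak facial discrimination.
- **Fallback:** metalation is decoupled from addition, and the metal is changed. It sets out from 18, which is lithiated as before and trapped with Bu3SnCl to give the isolable tributyl(dihydrofuranyl)stannane F3. Tin–lithium exchange with n-BuLi at −78 °C regenerates 19 free of t-BuLi. Stirring with anhydrous CeCl3 gives the less basic and bulkier dichloro(dihydrofuranyl)cerium reagent F4. This adds to 10 at −78 °C, and the route is rejoined at 20.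

3. Step 14.
- **Processes at risk:**
  - 1,3-hydroxyl shift or ionisation of the free propargylic alcohol on gold (Meyer–Schuster path);
  - retro-aldol opening of the C1–C5 bond once the β-hydroxy ketone is unmasked.
- **Fallback:** the alkyne is hydrated while C1–O is still silylated, and the carbinol is freed last under acidic fluoride. It sets out from 22. K2CO3 (catalytic) in MeOH at 0 °C removes only the C-silyl group to give the ethynyl TES ether F5. Ph3PAuNTf2 and water in dioxane hydrate it to the acetyl TES ether F6. HF·pyridine in THF then cleaves the TES ether, and the route is rejoined at 24.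

Further compounds
F1 | step 12 | 4-hydroxy-2,3-dimethyl-4-{(5S)-5-methyl-5-[(4R,8R)-4,8,12-trimethyltridecyl]-4,5-dihydrofuran-2-yl}cyclobut-2-en-1-one (both carbinol epimers) | CC1=C(C)C(O)(C2=CC[C@](C)(CCC[C@H](C)CCC[C@H](C)CCCC(C)C)O2)C1=O
F2 | step 12 | (2S)-2,7,8-trimethyl-2-[(4R,8R)-4,8,12-trimethyltridecyl]-1-oxaspiro[4.4]non-7-ene-6,9-dione | CC1=C(C)C(=O)C2(CC[C@](C)(CCC[C@H](C)CCC[C@H](C)CCCC(C)C)O2)C1=O
F3 | step 11 | tributyl{(5S)-5-methyl-5-[(4R,8R)-4,8,12-trimethyltridecyl]-4,5-dihydrofuran-2-yl}stannane | CCCC[Sn](CCCC)(CCCC)C1=CC[C@](C)(CCC[C@H](C)CCC[C@H](C)CCCC(C)C)O1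
F4 | step 11 | dichloro{(5S)-5-methyl-5-[(4R,8R)-4,8,12-trimethyltridecyl]-4,5-dihydrofuran-2-yl}cerium | Cl[Ce](Cl)C1=CC[C@](C)(CCC[C@H](C)CCC[C@H](C)CCCC(C)C)O1
F5 | step 14 | (2S,5R,9S)-9-ethynyl-2,7,8-trimethyl-9-(triethylsilyloxy)-2-[(4R,8R)-4,8,12-trimethyltridecyl]-1-oxaspiro[4.4]non-7-en-6-one | C#C[C@]1(O[Si](CC)(CC)CC)C(C)=C(C)C(=O)[C@@]12CC[C@](C)(CCC[C@H](C)CCC[C@H](C)CCCC(C)C)O2
F6 | step 14 | (2S,5R,9S)-9-acetyl-2,7,8-trimethyl-9-(triethylsilyloxy)-2-[(4R,8R)-4,8,12-trimethyltridecyl]-1-oxaspiro[4.4]non-7-en-6-one | CC(=O)[C@]1(O[Si](CC)(CC)CC)C(C)=C(C)C(=O)[C@@]12CC[C@](C)(CCC[C@H](C)CCC[C@H](C)CCCC(C)C)O2
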